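**Retrosynthetic overview**
1. Target 23 comes from alcohol 22 by benzoylation. The seven-membered ring (ring C) is closed last, through the bond C9a–C9 (aryl carbon to carbinol carbon), by a fluoride-triggered intramolecular para-hydroxyalkylation of a phenoxide by the aldehyde of 19, finished in the same pot by O-methylation.
2. Enabling feature: the oxygen on C3 of the benzo ring (ring B, the middle of its three oxygens) is para to C9a, and both its ortho carbons (C2, C4) carry OMe. Kept as a silyl-masked phenol, it makes C9a (the least nucleophilic carbon of a trimethoxybenzene) the only productive carbon nucleophile, under basic conditions that the acid-labile 4-aryl-2,6-dimethoxycyclohexadienone (ring A) tolerates. The activating phenoxide is removed by becoming the 3-OMe group.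
3. The quaternary spiro carbon C5 comes from Birch reductive alkylation of biaryl 6 with iodide 13. The dienone carbonyl C4' comes from oxidation of the doubly allylic CH2 of the resulting 1,4-diene.
4. The C7 and C8 methyl centres come from C2-symmetric (2S,3S)-2,3-dimethylbutane-1,4-diol 10, made by auxiliary-controlled oxidative enolate dimerisation of two molecules of 7. Biaryl 6 comes from ortho-lithiation and Negishi coupling of silylated 2,6-dimethoxyphenol.
5. Ring order: rings A and B are joined as a biaryl, ring A is dearomatised to the dienone, and ring C is formed last.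

Key step: step 11

Remark: the spiro carbon is not a stereocentre (the two arms of the dienone are identical), so the task is C7 (R), C8 (S), C9 (R), meaning 7-CH3/8-CH3 trans and 8-CH3/9-O trans on ring C; atom numbers are those of the spiro[benzo[7]annulene-5,1'-cyclohexadiene] skeleton, and 1, 3 and 7 are taken as catalogue compounds.

Step 1
Reactants: 1 2,6-dimethoxyphenol
Product: 2 (2,6-dimethoxyphenoxy)tri(propan-2-yl)silane
Conditions: i-Pr3SiCl, imidazole, DMF, 60 °C
Reagents that add atoms: chlorotri(propan-2-yl)silane, CC(C)[Si](Cl)(C(C)C)C(C)C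
Why: Silyl ether formation at the phenol; the triisopropylsilyl ether flanked by two methoxy groups should survive n-BuLi, Li/NH3, peroxide oxidation and buffered HF, and is the fluoride-labile mask of the phenoxide needed in step 11.

Step 2
Reactants: 2 (2,6-dimethoxyphenoxy)tri(propan-2-yl)silane; 3 1-bromo-3,5-dimethoxybenzene
Product: 6 [(2,3',4,5'-tetramethoxy[1,1'-biphenyl]-3-yl)oxy]tri(propan-2-yl)silane, via aryllithium 4 (not isolated), via arylzinc chloride 5 (not isolated)
Conditions: n-BuLi, TMEDA, THF, 0 °C; ZnCl2, 0 °C to rt; then 3, Pd(PPh3)4 (3 mol %), 60 °C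
Reagents that add atoms: none
Why: Directed ortho-metalation occurs at the C–H ortho to a methoxy group (the two such positions are equivalent), transmetalation gives the arylzinc, and Negishi cross-coupling with 3 forms the biaryl bond.

Step 3
Reactants: 7 (4R)-4-benzyl-3-propanoyl-1,3-oxazolidin-2-one
Product: 9 (2S,3S)-1,4-bis[(4R)-4-benzyl-2-oxo-1,3-oxazolidin-3-yl]-2,3-dimethylbutane-1,4-dione, via lithium Z-enolate 8 (not isolated)
Conditions: LiN(i-Pr)2 (1.05 equiv per 7), THF, −78 °C; then TiCl4 (1.1 equiv per 7), −78 °C to rt; two molecules of 7 give one molecule of 9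
Reagents that add atoms: (4R)-4-benzyl-3-propanoyl-1,3-oxazolidin-2-one (second molecule of 7), CCC(=O)N1[C@H](Cc2ccccc2)COC1=O
Why: Oxidative enolate homocoupling: two molecules of the chelated Z-enolate 8 are each oxidised by TiCl4 (titanium going from the tetravalent to the trivalent state) and their α-carbons join on the enolate face opposite the benzyl group of the (4R)-oxazolidinone, which sets both new centres as S and gives the C2-symmetric dimer.

Step 4
Reactants: 9 (2S,3S)-1,4-bis[(4R)-4-benzyl-2-oxo-1,3-oxazolidin-3-yl]-2,3-dimethylbutane-1,4-dione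
Product: 10 (2S,3S)-2,3-dimethylbutane-1,4-diol
Conditions: LiBH4, MeOH (2 equiv), THF, 0 °C to rt
Reagents that add atoms: none
Why: Hydride reduction of the two N-acyl carbonyls (reductive auxiliary cleavage) releases the diol without enolisation, so the two methyl-bearing centres are kept and the auxiliary is returned.

Step 5
Reactants: 10 (2S,3S)-2,3-dimethylbutane-1,4-diol
Product: 12 (2S,3S)-4-{[tert-butyl(dimethyl)silyl]oxy}-2,3-dimethylbutan-1-ol, via sodium monoalkoxide 11 (not isolated)
Conditions: NaH (1.0 equiv), THF, rt; then t-BuMe2SiCl (1.0 equiv), rt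
Reagents that add atoms: tert-butylchlorodimethylsilane, CC(C)(C)[Si](C)(C)Cl
Why: Monosilylation of a symmetric diol through its monosodium alkoxide 11; because 10 is C2-symmetric the two hydroxyl groups are equivalent and a single mono-ether should result.

Step 6
Reactants: 12 (2S,3S)-4-{[tert-butyl(dimethyl)silyl]oxy}-2,3-dimethylbutan-1-ol
Product: 13 tert-butyl{[(2S,3S)-4-iodo-2,3-dimethylbutyl]oxy}dimethylsilane
Conditions: I2, PPh3, imidazole, CH2Cl2, 0 °C to rt
Reagents that add atoms: iodine, II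
Why: Appel-type iodination of the primary alcohol by SN2 at CH2, which leaves the two stereocentres and the silyl ether untouched.

Step 7
Reactants: 6 [(2,3',4,5'-tetramethoxy[1,1'-biphenyl]-3-yl)oxy]tri(propan-2-yl)silane; 13 tert-butyl{[(2S,3S)-4-iodo-2,3-dimethylbutyl]oxy}dimethylsilane
Product: 15 tert-butyl{[(2S,3R)-4-(1-{2,4-dimethoxy-3-[tri(propan-2-yl)silyloxy]phenyl}-3,5-dimethoxycyclohexa-2,5-dien-1-yl)-2,3-dimethylbutyl]oxy}dimethylsilane, via lithium cyclohexadienide 14 (not isolated)
Conditions: Li (2.2 equiv), NH3/THF, −78 °C; then 13 in THF, −78 °C; NH4Cl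
Reagents that add atoms: none
Why: Birch reductive alkylation of a biaryl: the 3,5-dimethoxyphenyl ring (ring A) accepts the two electrons because its methoxy groups are meta to the charge-bearing carbons C1 and C4 whereas ring B has ortho and para oxygen donors, ammonia protonates C4, and the aryl-stabilised dienyl anion 14 is alkylated by SN2 at its central carbon C1 to create the quaternary (later spiro) carbon; the chain centres take no part.

Step 8
Reactants: 15 tert-butyl{[(2S,3R)-4-(1-{2,4-dimethoxy-3-[tri(propan-2-yl)silyloxy]phenyl}-3,5-dimethoxycyclohexa-2,5-dien-1-yl)-2,3-dimethylbutyl]oxy}dimethylsilane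
Product: 17 4-[(2R,3S)-4-{[tert-butyl(dimethyl)silyl]oxy}-2,3-dimethylbutyl]-4-{2,4-dimethoxy-3-[tri(propan-2-yl)silyloxy]phenyl}-2,6-dimethoxycyclohexa-2,5-dien-1-one, via bis-allylic tert-butyl peroxide 16 (not isolated)
Conditions: Rh2(cap)4 (cap = caprolactamate, 1 mol %), t-BuOOH (70% in water, 5 equiv), K2CO3, CH2Cl2, rt
Reagents that add atoms: tert-butyl hydroperoxide, CC(C)(C)OO
Why: Metal-catalysed allylic C–H oxidation with t-BuOOH (peroxyl radical chain): the only allylic hydrogens are those of the doubly allylic CH2 between the two enol ethers, which should be converted via mixed peroxide 16 into the carbonyl of the cross-conjugated dienone, the usual fate of 3,3-disubstituted cyclohexa-1,4-dienes from Birch alkylations.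

Step 9
Reactants: 17 4-[(2R,3S)-4-{[tert-butyl(dimethyl)silyl]oxy}-2,3-dimethylbutyl]-4-{2,4-dimethoxy-3-[tri(propan-2-yl)silyloxy]phenyl}-2,6-dimethoxycyclohexa-2,5-dien-1-one
Product: 18 4-{2,4-dimethoxy-3-[tri(propan-2-yl)silyloxy]phenyl}-4-[(2R,3S)-4-hydroxy-2,3-dimethylbutyl]-2,6-dimethoxycyclohexa-2,5-dien-1-one
Conditions: HF·pyridine, pyridine, THF, 0 °C to rt
Reagents that add atoms: none
Why: Silyl ether cleavage under acidic fluoride, where the primary alkyl tert-butyldimethylsilyl ether is removed much faster than the hindered aryl triisopropylsilyl ether.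

Step 10
Reactants: 18 4-{2,4-dimethoxy-3-[tri(propan-2-yl)silyloxy]phenyl}-4-[(2R,3S)-4-hydroxy-2,3-dimethylbutyl]-2,6-dimethoxycyclohexa-2,5-dien-1-one
Product: 19 (2S,3R)-4-(1-{2,4-dimethoxy-3-[tri(propan-2-yl)silyloxy]phenyl}-3,5-dimethoxy-4-oxocyclohexa-2,5-dien-1-yl)-2,3-dimethylbutanal
Conditions: Dess–Martin periodinane, NaHCO3, CH2Cl2, 0 °C to rt
Reagents that add atoms: none
Why: Dess–Martin oxidation under buffered conditions should convert the primary alcohol into the aldehyde without epimerising the adjacent methyl-bearing centre.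

Step 11
Reactants: 19 (2S,3R)-4-(1-{2,4-dimethoxy-3-[tri(propan-2-yl)silyloxy]phenyl}-3,5-dimethoxy-4-oxocyclohexa-2,5-dien-1-yl)-2,3-dimethylbutanal
Product: 22 (7R,8S,9R)-9-hydroxy-2,3,3',4,5'-pentamethoxy-7,8-dimethyl-6,7,8,9-tetrahydro-4'H-spiro[benzo[7]annulene-5,1'-cyclohexa[2,5]dien]-4'-one, via open-chain phenoxide 20 (not isolated), via cyclised phenoxide 21 (not isolated)
Conditions: Bu4NF (1.1 equiv), THF, 0 °C to rt; then MeI (5 equiv), rt
Reagents that add atoms: iodomethane, CI
Why: Fluoride cleaves the aryl O–Si bond to give tetrabutylammonium phenoxide 20, whose para carbon C9a adds to the aldehyde carbon C9, the resulting cyclohexadienone tautomerises to phenoxide 21 with the proton ending on the new alkoxide, and MeI then caps the phenoxide oxygen as the third methoxy group, which also shuts off retro-addition. The closest known reaction type is the base-mediated para-hydroxyalkylation of phenoxides by aldehydes (Lederer–Manasse reaction, intramolecular phenolic aldol), run here directly after fluoride desilylation. The only ring closed is the seven-membered carbocycle, by 7-exo-trig attack of an arene carbon on the C=O group. The new centre C9 is controlled by the existing C8 and C7 centres: in the chair-like ring-forming transition state the two methyl groups and the forming C–O bond should sit pseudo-equatorial, which gives 9-OH trans to 8-CH3 (9R), and because the addition is reversible this all-trans isomer should also be the thermodynamic product. The step needs carbon over oxygen attack, para over ortho attack and ring closure faster than enolisation of the aldehyde: both ortho carbons carry OMe (attack through C4 would give a non-aromatisable, reversibly formed dienone), only para attack is followed by re-aromatisation, and the 2,6-dimethoxydienone is a poor Michael acceptor. Basic conditions are chosen because under acid C9a is the least nucleophilic position of a trimethoxybenzene and the 4-aryl dienone would undergo dienone–phenol rearrangement.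

Step 12
Reactants: 22 (7R,8S,9R)-9-hydroxy-2,3,3',4,5'-pentamethoxy-7,8-dimethyl-6,7,8,9-tetrahydro-4'H-spiro[benzo[7]annulene-5,1'-cyclohexa[2,5]dien]-4'-one
Product: 23 (7R,8S,9R)-2,3,3',4,5'-pentamethoxy-7,8-dimethyl-4'-oxo-6,7,8,9-tetrahydro-4'H-spiro[benzo[7]annulene-5,1'-cyclohexa[2,5]dien]-9-yl benzoate
Conditions: PhCOCl, Et3N, DMAP (cat.), CH2Cl2, 0 °C to rt
Reagents that add atoms: benzoyl chloride, O=C(Cl)c1ccccc1
Why: DMAP-catalysed acylation of the secondary benzylic alcohol with benzoyl chloride (esterification), which takes place at oxygen with retention at C9.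

**Compound list**
1 | 2,6-dimethoxyphenol | COc1cccc(OC)c1O | starting material
2 | (2,6-dimethoxyphenoxy)tri(propan-2-yl)silane | COc1cccc(OC)c1O[Si](C(C)C)(C(C)C)C(C)C | intermediate
3 | 1-bromo-3,5-dimethoxybenzene | COc1cc(Br)cc(OC)c1 | starting material
4 | {2,4-dimethoxy-3-[tri(propan-2-yl)silyloxy]phenyl}lithium | [Li]c1ccc(OC)c(O[Si](C(C)C)(C(C)C)C(C)C)c1OC | intermediate
5 | chloro{2,4-dimethoxy-3-[tri(propan-2-yl)silyloxy]phenyl}zinc | Cl[Zn]c1ccc(OC)c(O[Si](C(C)C)(C(C)C)C(C)C)c1OC | intermediate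
6 | [(2,3',4,5'-tetramethoxy[1,1'-biphenyl]-3-yl)oxy]tri(propan-2-yl)silane | COc1cc(OC)cc(-c2ccc(OC)c(O[Si](C(C)C)(C(C)C)C(C)C)c2OC)c1 | intermediate
7 | (4R)-4-benzyl-3-propanoyl-1,3-oxazolidin-2-one | CCC(=O)N1[C@H](Cc2ccccc2)COC1=O | starting material
8 | lithium (1Z)-1-[(4R)-4-benzyl-2-oxo-1,3-oxazolidin-3-yl]prop-1-en-1-olate | C/C=C(\O[Li])N1[C@H](Cc2ccccc2)COC1=O | intermediate
9 | (2S,3S)-1,4-bis[(4R)-4-benzyl-2-oxo-1,3-oxazolidin-3-yl]-2,3-dimethylbutane-1,4-dione | O=C([C@@H](C)[C@H](C)C(=O)N1[C@H](Cc2ccccc2)COC1=O)N1[C@H](Cc2ccccc2)COC1=O | intermediate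
10 | (2S,3S)-2,3-dimethylbutane-1,4-diol | OC[C@@H](C)[C@H](C)CO | intermediate
11 | sodium (2S,3S)-4-hydroxy-2,3-dimethylbutan-1-olate | [Na+].[O-]C[C@@H](C)[C@H](C)CO | intermediate
12 | (2S,3S)-4-{[tert-butyl(dimethyl)silyl]oxy}-2,3-dimethylbutan-1-ol | OC[C@@H](C)[C@H](C)CO[Si](C)(C)C(C)(C)C | intermediate
13 | tert-butyl{[(2S,3S)-4-iodo-2,3-dimethylbutyl]oxy}dimethylsilane | IC[C@@H](C)[C@H](C)CO[Si](C)(C)C(C)(C)C | intermediate
14 | lithium 1-{2,4-dimethoxy-3-[tri(propan-2-yl)silyloxy]phenyl}-3,5-dimethoxycyclohexa-2,5-dien-1-ide | [Li]C1(C=C(OC)CC(OC)=C1)c1ccc(OC)c(O[Si](C(C)C)(C(C)C)C(C)C)c1OC | intermediate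
15 | tert-butyl{[(2S,3R)-4-(1-{2,4-dimethoxy-3-[tri(propan-2-yl)silyloxy]phenyl}-3,5-dimethoxycyclohexa-2,5-dien-1-yl)-2,3-dimethylbutyl]oxy}dimethylsilane | COC1=CC(C[C@@H](C)[C@H](C)CO[Si](C)(C)C(C)(C)C)(C=C(OC)C1)c1ccc(OC)c(O[Si](C(C)C)(C(C)C)C(C)C)c1OC | intermediate
16 | 4-(tert-butylperoxy) derivative of 15, peroxide on the ring CH between the two enol ethers (either epimer) | COC1=CC(C[C@@H](C)[C@H](C)CO[Si](C)(C)C(C)(C)C)(C=C(OC)C1OOC(C)(C)C)c1ccc(OC)c(O[Si](C(C)C)(C(C)C)C(C)C)c1OC | intermediate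
17 | 4-[(2R,3S)-4-{[tert-butyl(dimethyl)silyl]oxy}-2,3-dimethylbutyl]-4-{2,4-dimethoxy-3-[tri(propan-2-yl)silyloxy]phenyl}-2,6-dimethoxycyclohexa-2,5-dien-1-one | COC1=CC(C[C@@H](C)[C@H](C)CO[Si](C)(C)C(C)(C)C)(C=C(OC)C1=O)c1ccc(OC)c(O[Si](C(C)C)(C(C)C)C(C)C)c1OC | intermediate
18 | 4-{2,4-dimethoxy-3-[tri(propan-2-yl)silyloxy]phenyl}-4-[(2R,3S)-4-hydroxy-2,3-dimethylbutyl]-2,6-dimethoxycyclohexa-2,5-dien-1-one | COC1=CC(C[C@@H](C)[C@H](C)CO)(C=C(OC)C1=O)c1ccc(OC)c(O[Si](C(C)C)(C(C)C)C(C)C)c1OC | intermediate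
19 | (2S,3R)-4-(1-{2,4-dimethoxy-3-[tri(propan-2-yl)silyloxy]phenyl}-3,5-dimethoxy-4-oxocyclohexa-2,5-dien-1-yl)-2,3-dimethylbutanal | COC1=CC(C[C@@H](C)[C@H](C)C=O)(C=C(OC)C1=O)c1ccc(OC)c(O[Si](C(C)C)(C(C)C)C(C)C)c1OC | intermediate
20 | tetrabutylammonium 3-{1-[(2R,3S)-2,3-dimethyl-4-oxobutyl]-3,5-dimethoxy-4-oxocyclohexa-2,5-dien-1-yl}-2,6-dimethoxyphenolate | COC1=CC(C[C@@H](C)[C@H](C)C=O)(C=C(OC)C1=O)c1ccc(OC)c([O-])c1OC.CCCC[N+](CCCC)(CCCC)CCCC | intermediate
21 | tetrabutylammonium (7R,8S,9R)-9-hydroxy-2,3',4,5'-tetramethoxy-7,8-dimethyl-4'-oxo-6,7,8,9-tetrahydrospiro[benzo[7]annulene-5,1'-cyclohexa[2,5]dien]-3-olate | COC1=CC2(C=C(OC)C1=O)C[C@@H](C)[C@H](C)[C@@H](O)c1cc(OC)c([O-])c(OC)c12.CCCC[N+](CCCC)(CCCC)CCCC | intermediate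
22 | (7R,8S,9R)-9-hydroxy-2,3,3',4,5'-pentamethoxy-7,8-dimethyl-6,7,8,9-tetrahydro-4'H-spiro[benzo[7]annulene-5,1'-cyclohexa[2,5]dien]-4'-one | COC1=CC2(C=C(OC)C1=O)C[C@@H](C)[C@H](C)[C@@H](O)c1cc(OC)c(OC)c(OC)c12 | intermediate
23 | (7R,8S,9R)-2,3,3',4,5'-pentamethoxy-7,8-dimethyl-4'-oxo-6,7,8,9-tetrahydro-4'H-spiro[benzo[7]annulene-5,1'-cyclohexa[2,5]dien]-9-yl benzoate | COC1=CC2(C=C(OC)C1=O)C[C@@H](C)[C@H](C)[C@@H](OC(=O)c1ccccc1)c1cc(OC)c(OC)c(OC)c12 | target

Total step count: 12. Longest linear sequence: 10 steps (steps 3 to 12, from 7).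

**Steps most likely to fail**

Step 8. The peroxyl-radical chain may attack the electron-rich enol ether double bonds, or degrade the ring, faster than it converts the CH2 group. The fallback runs from 15 back to 17 and replaces the radical oxidation by a pericyclic hydroxylation followed by alcohol oxidation. Catalytic SeO2 with t-BuOOH in CH2Cl2/pyridine should hydroxylate the same position by an ene reaction and [2,3]-sigmatropic shift, giving the doubly allylic alcohol 4-[(2R,3S)-4-{[tert-butyl(dimethyl)silyl]oxy}-2,3-dimethylbutyl]-4-{2,4-dimethoxy-3-[tri(propan-2-yl)silyloxy]phenyl}-2,6-dimethoxycyclohexa-2,5-dien-1-ol F1 (either carbinol epimer). MnO2 in CH2Cl2 should then oxidise it to dienone 17.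

Step 11. The phenoxide may deprotonate the α-branched aldehyde (epimerisation at C8, or conjugate addition of the enolate to the dienone) faster than its para carbon adds, the addition equilibrium may stay on the open-chain side, or the cyclised phenoxide may lose hydroxide to a quinone methide before it is methylated. The fallback runs from 18 back to 22 and closes the same bond irreversibly by an organochromium addition; the free phenol is used only to direct a halogen to the future C9a. Bu4NF on 18 should give 4-(3-hydroxy-2,4-dimethoxyphenyl)-4-[(2R,3S)-4-hydroxy-2,3-dimethylbutyl]-2,6-dimethoxycyclohexa-2,5-dien-1-one F2. N-Iodosuccinimide in MeCN at 0 °C should then iodinate para to the free hydroxyl, giving 4-(3-hydroxy-6-iodo-2,4-dimethoxyphenyl)-4-[(2R,3S)-4-hydroxy-2,3-dimethylbutyl]-2,6-dimethoxycyclohexa-2,5-dien-1-one F3. MeI/K2CO3 in acetone should give the aryl methyl ether 4-[(2R,3S)-4-hydroxy-2,3-dimethylbutyl]-4-(6-iodo-2,3,4-trimethoxyphenyl)-2,6-dimethoxycyclohexa-2,5-dien-1-one F4, and Dess–Martin oxidation should give (2S,3R)-4-[1-(6-iodo-2,3,4-trimethoxyphenyl)-3,5-dimethoxy-4-oxocyclohexa-2,5-dien-1-yl]-2,3-dimethylbutanal F5. CrCl2 with catalytic NiCl2 in DMF (Nozaki–Hiyama–Kishi reaction) should then close the seven-membered ring to 22.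

Step 7. In liquid ammonia the hindered dienyl anion may act as a base toward the β-branched iodide (elimination) or be protonated, and lithium amide may attack the aryl silyl ether. The fallback runs from 6 back to 15; it separates reduction from alkylation and uses a more reactive electrophile in an amide-free medium. Li/NH3 with t-BuOH should give the 1,4-dihydrobiaryl [3-(3,5-dimethoxycyclohexa-2,5-dien-1-yl)-2,6-dimethoxyphenoxy]tri(propan-2-yl)silane F6. Separately, alcohol 12 with Tf2O/2,6-lutidine should give (2S,3S)-4-{[tert-butyl(dimethyl)silyl]oxy}-2,3-dimethylbutyl trifluoromethanesulfonate F7. n-BuLi in THF/HMPA at −78 °C should regenerate anion 14 from F6 at its doubly allylic, benzylic C–H, and F7 should alkylate it to 15.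

**Further compounds**
F1 | step 8 | 4-[(2R,3S)-4-{[tert-butyl(dimethyl)silyl]oxy}-2,3-dimethylbutyl]-4-{2,4-dimethoxy-3-[tri(propan-2-yl)silyloxy]phenyl}-2,6-dimethoxycyclohexa-2,5-dien-1-ol (either carbinol epimer) | COC1=CC(C[C@@H](C)[C@H](C)CO[Si](C)(C)C(C)(C)C)(C=C(OC)C1O)c1ccc(OC)c(O[Si](C(C)C)(C(C)C)C(C)C)c1OC
F2 | step 11 | 4-(3-hydroxy-2,4-dimethoxyphenyl)-4-[(2R,3S)-4-hydroxy-2,3-dimethylbutyl]-2,6-dimethoxycyclohexa-2,5-dien-1-one | COC1=CC(C[C@@H](C)[C@H](C)CO)(C=C(OC)C1=O)c1ccc(OC)c(O)c1OC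
F3 | step 11 | 4-(3-hydroxy-6-iodo-2,4-dimethoxyphenyl)-4-[(2R,3S)-4-hydroxy-2,3-dimethylbutyl]-2,6-dimethoxycyclohexa-2,5-dien-1-one | COC1=CC(C[C@@H](C)[C@H](C)CO)(C=C(OC)C1=O)c1c(I)cc(OC)c(O)c1OC
F4 | step 11 | 4-[(2R,3S)-4-hydroxy-2,3-dimethylbutyl]-4-(6-iodo-2,3,4-trimethoxyphenyl)-2,6-dimethoxycyclohexa-2,5-dien-1-one | COC1=CC(C[C@@H](C)[C@H](C)CO)(C=C(OC)C1=O)c1c(I)cc(OC)c(OC)c1OC
F5 | step 11 | (2S,3R)-4-[1-(6-iodo-2,3,4-trimethoxyphenyl)-3,5-dimethoxy-4-oxocyclohexa-2,5-dien-1-yl]-2,3-dimethylbutanal | COC1=CC(C[C@@H](C)[C@H](C)C=O)(C=C(OC)C1=O)c1c(I)cc(OC)c(OC)c1OC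
F6 | step 7 | [3-(3,5-dimethoxycyclohexa-2,5-dien-1-yl)-2,6-dimethoxyphenoxy]tri(propan-2-yl)silane | COC1=CC(C=C(OC)C1)c1ccc(OC)c(O[Si](C(C)C)(C(C)C)C(C)C)c1OC
F7 | step 7 | (2S,3S)-4-{[tert-butyl(dimethyl)silyl]oxy}-2,3-dimethylbutyl trifluoromethanesulfonate | O=S(=O)(OC[C@@H](C)[C@H](C)CO[Si](C)(C)C(C)(C)C)C(F)(F)F
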